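**The pitfall.** Averaging a closed-flask curve over a tank's spread of stays is sound for first-order steps. It fails once one species changes the fate of another, so I test that first.

| flask | substrate | remark | time |
|---|---|---|---|
| eta | 0.36 M | run made earlier |  |
| theta | 0.24 M | run made earlier |  |
| delta | 0.54 M | run made earlier |  |
| green | 0.36 M | everything together in a closed stirred flask, run for 2.0 h | 2.0 h |
| ochre | 0.36 M | a single well-mixed tank run continuously and read at steady state, 2.0 h in it on average |  |

- eta (time / min: ring / %): 10.0: 18.7; 15.0: 23.8; 25.0: 31.8; 40.0: 36.1; 80.0: 34.3; 120: 31.7
- theta (time / h: ring / %): 0.200: 21.1; 0.333: 28.8; 0.500: 34.2; 0.833: 34.0; 1.33: 33.1; 2.50: 30.0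
- delta (time / h: ring / %): 0.417: 32.9; 0.833: 37.6; 1.33: 36.5; 1.50: 34.4; 2.00: 33.0; 2.50: 31.4

(standard deviation of a reading: 0.5 percentage points)

- a species is counted by the substrate in it: one open dimer or idle adduct counts as two
- amounts and yields of ring count idle adduct too
- the stated concentrations are those of everything mixed, before any reaction; amounts are the same in each set-up
- steps under discussion: 2 substrate -> open dimer; substrate + ring <-> idle adduct; substrate <-> ring; ring <-> isomer of the product
- the earlier runs were made in a closed, stirred flask
- in an amount of ring, one idle adduct counts as one ring

* the set-up with the highest amount of ring at the outlet or at the end, in percent of the substrate put in ("none" if the first two lie within 2 percentage points) (green / ochre / none)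
* amount of ring at the outlet or at the end, in percent of the substrate put in, green
* amount of ring at the outlet or at the end, in percent of the substrate put in, ochre

**The test.** At 0.833 h the delta run, richest in substrate, reads 37.6% of ring, and the theta run, poorest, reads 34.0%. That gap of 3.6 percentage points is more than the scatter. At 2.50 h the gap reads 1.4 points, with the same sign. So more ring stands where more substrate was charged.

**The clock.** Early on, I read ring as the substrate lost. The eta run's first reading then gives 1.24 /h, my substrate clock, the first-order constant of substrate's fall read from the earliest ring. The theta run gives 1.18 /h.

**The vessels.** In closed green, my clock puts the share of substrate left at the end at the exponential of minus clock times time, 8.34%. In tank ochre, feed balances outflow plus reaction, so my clock puts the share at one over one plus clock times mean stay, 28.7%, which is more than its figure for green. On my clock a closed flask holds that share at age 1.00 h, and the eta run brackets this age with 36.1% and 34.3%.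

**The forecast.** It gives 31.7% for green, 29% for ochre and green as best, on the ground that “near-linear kinetics let me weight the batch curve”. My own reckoning differs. I take that ochre figure as the low end and the eta bracket's middle as the high end. Their midpoint, 32.1%, lies within 2 points of green's 31.7%, so I expect no winner.

**The flask.** Green gives 32.1% and ochre 33.3%, less than 2 points apart, so the answer is none.

    2 substrate → open dimer (k = 8.10 × 10⁻⁵ /M/s)
    substrate + ring ⇌ idle adduct, settled at all times (K = 55.0 /M)
    substrate ⇌ ring (K = 2.60, k = 4.10 × 10⁻⁴ /s)
    ring ⇌ isomer of the product (K = 3.60, k = 0.00160 /s)

Free ring's half-life towards the isomer, forward step alone, is 0.12 h, shorter than green's 2.0 h and shorter than the 0.559 h half-life of substrate on my clock. The amount of ring also counts idle adduct, and in green the equilibrium constant of that tying up times starting substrate is 20.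

The readings were generated by integration with constants of no real substance; the scatter is artificial.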